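**Retrosynthetic overview**
- Target ⇐ regioselective dehydration of a C4 tertiary carbinol ⇐ transannular C1–C5 closure of a 10-membered (1(10)E,4E)-prenylgermacradien-6-ol through its hydroxyl-directed 4,5-epoxide. This mirrors the presumed biogenesis: acyclic C20 chain → 10-membered ring → hydroazulene.
- 10-membered ring ⇐ C5–C6 closure (alkenyl iodide onto aldehyde) of an acyclic diacetoxy iodo aldehyde.
- Acyclic chain ⇐ keto lactone (C9 reduction; lactone → Weinreb amide → aldehyde; both acetates installed together).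
- Keto lactone ⇐ C7–C8 oxidative coupling of a cis-4-methyl-5-prenyl butanolide enolate with an iodo dienone enolate.
- Ring order: the 10-membered carbocycle first; then the five- and seven-membered rings together in the transannular step.

Assumption: atom labels C1–C15 follow the usual dictyol numbering (C1/C5 ring fusion, C3=C4 ring olefin, C6 carbinol, C7 side-chain-bearing carbon, C9 acetoxy carbon, C10 methylidene carbon, C11–C15 side chain) and are used for all intermediates.

**Route**

Step 1
Reactants: 1 pent-4-yn-1-ol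
Product: 3 (E)-5-iodo-4-methylpent-4-en-1-ol, via alkenylalane 2 (not isolated)
Conditions: AlMe3 (3 equiv), Cp2ZrCl2 (0.25 equiv), CH2Cl2, 0 °C → rt; then I2, THF, −30 → 0 °C
Reagents that add atoms: trimethylaluminium C[Al](C)C; iodine II
Why: Negishi zirconium-catalysed carboalumination adds Me and Al syn across the terminal alkyne (Al at the terminus, the hydroxyl riding as its aluminium alkoxide) and iodinolysis with retention gives the (E)-iodoalkene that later becomes C4=C5.

Step 2
Reactants: 3 (E)-5-iodo-4-methylpent-4-en-1-ol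
Product: 4 (E)-5-iodo-4-methylpent-4-enal
Conditions: Dess–Martin periodinane, pyridine, CH2Cl2, 0 °C → rt
Reagents that add atoms: none
Why: Dess–Martin oxidation of the primary alcohol is mild and buffered, so the alkenyl iodide and its geometry are untouched.

Step 3
Reactants: 4 (E)-5-iodo-4-methylpent-4-enal; 5 3-(triphenylphosphoranylidene)butan-2-one
Product: 6 (3E,7E)-8-iodo-3,7-dimethylocta-3,7-dien-2-one
Conditions: toluene, 90 °C
Reagents that add atoms: none
Why: Wittig olefination with the stabilised acyl ylide is under thermodynamic control and gives the (E)-trisubstituted enone (future C1=C10 next to the C9 carbonyl), with no stereocentre formed.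

Step 4
Reactants: 7 4-methylpent-3-en-1-ol
Product: 8 4-methylpent-3-enal
Conditions: Dess–Martin periodinane, pyridine, CH2Cl2, 0 °C; used at once as a solution
Reagents that add atoms: none
Why: Dess–Martin oxidation with pyridine buffer gives the β,γ-unsaturated aldehyde without moving the alkene into conjugation.

Step 5
Reactants: 8 4-methylpent-3-enal
Product: 10 (3S,4S)-3,7-dimethylocta-1,6-dien-4-ol, via borinate ester 9 (not isolated)
Conditions: cis-2-butene, KOt-Bu, n-BuLi, THF, −78 → −45 °C; (+)-Ipc2BOMe, −78 °C; BF3·OEt2; then 8, −78 °C; then NaOH, H2O2, 0 °C → rt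
Reagents that add atoms: cis-but-2-ene C/C=C\C
Why: Brown crotylboration runs through a closed chair transition state in which the (Z)-crotyl geometry fixes the syn C11/C12 relationship and the (+)-isopinocampheyl ligands (from (−)-α-pinene) select the aldehyde Re face, giving the (3S,4S) alcohol after oxidative cleavage of the borinate.

Step 6
Reactants: 10 (3S,4S)-3,7-dimethylocta-1,6-dien-4-ol
Product: 12 (3S,4S)-3,7-dimethyloct-6-ene-1,4-diol, via trialkylborane 11 (not isolated)
Conditions: 9-BBN (2.2 equiv), THF, 0 °C → rt; then NaOH, H2O2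
Reagents that add atoms: hydrogen peroxide OO
Why: Hydroboration–oxidation with 9-BBN is anti-Markovnikov and selective for the monosubstituted alkene over the trisubstituted prenyl alkene, so only the terminal carbon (future C6) is oxygenated and no stereocentre changes.

Step 7
Reactants: 12 (3S,4S)-3,7-dimethyloct-6-ene-1,4-diol
Product: 14 (4S,5S)-4-methyl-5-(3-methylbut-2-en-1-yl)oxolan-2-one, via lactol 13 (not isolated)
Conditions: TEMPO (10 mol %), PhI(OAc)2 (2.5 equiv), CH2Cl2, rt
Reagents that add atoms: none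
Why: TEMPO/PhI(OAc)2 oxidative lactonisation oxidises only the primary alcohol to the aldehyde, which is trapped by the C12 hydroxyl as the lactol and oxidised on to the γ-lactone, locking C11 and C12 cis on a five-membered ring.

Step 8
Reactants: 14 (4S,5S)-4-methyl-5-(3-methylbut-2-en-1-yl)oxolan-2-one; 6 (3E,7E)-8-iodo-3,7-dimethylocta-3,7-dien-2-one
Product: 17 (3S,4S,5S)-3-[(3E,7E)-8-iodo-3,7-dimethyl-2-oxoocta-3,7-dien-1-yl]-4-methyl-5-(3-methylbut-2-en-1-yl)oxolan-2-one, via lactone lithium enolate 15 (not isolated), via ketone lithium enolate 16 (not isolated)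
Conditions: 14 (1 equiv), 6 (1.5 equiv), LiN(i-Pr)2 (2.6 equiv), THF, −78 °C; then Fe(acac)3 (2.6 equiv), −78 → 0 °C
Reagents that add atoms: none
Why: Oxidative enolate heterocoupling (one-electron oxidation of the mixed lithium enolates by Fe(acac)3 and cross-coupling) forms C7–C8 on the lactone face anti to the cis C4-methyl and C5-prenyl groups, so the new epimerisable centre (C7) is set trans to the methyl group, which is also the thermodynamic isomer.

Step 9
Reactants: 17 keto lactone
Product: 18 (3S,4S,5S)-3-[(2R,3E,7E)-2-hydroxy-8-iodo-3,7-dimethylocta-3,7-dien-1-yl]-4-methyl-5-(3-methylbut-2-en-1-yl)oxolan-2-one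
Conditions: (S)-Me-CBS oxazaborolidine (0.3 equiv), BH3·SMe2, THF, −30 °C; MeOH quench
Reagents that add atoms: none
Why: Corey–Bakshi–Shibata reduction with the (S)-oxazaborolidine places the alkenyl group in the large-substituent position and gives the (R)-allylic alcohol at C9 under reagent control, leaving lactone, iodoalkene and alkenes intact.

Step 10
Reactants: 18 hydroxy lactone
Product: 20 (2S,3S,4S)-4-acetoxy-2-[(2R,3E,7E)-2-acetoxy-8-iodo-3,7-dimethylocta-3,7-dien-1-yl]-N-methoxy-N,3,7-trimethyloct-6-enamide, via dihydroxy amide 19 (not isolated)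
Conditions: AlMe3, MeNH(OMe)·HCl, CH2Cl2, 0 → 40 °C; then pyridine, Ac2O, DMAP, 0 °C → rt
Reagents that add atoms: N,O-dimethylhydroxylamine hydrochloride CNOC.Cl; acetic anhydride CC(=O)OC(C)=O
Why: Weinreb aminolysis of the γ-lactone by the aluminium amide frees the C12 alkoxide, and acetylation of both aluminium alkoxides (C9 and C12) in the same flask prevents relactonisation and installs both acetates of the target before the C6 oxygen exists, with no stereocentre touched.

Step 11
Reactants: 20 diacetoxy Weinreb amide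
Product: 21 (2S,3S,4S)-4-acetoxy-2-[(2R,3E,7E)-2-acetoxy-8-iodo-3,7-dimethylocta-3,7-dien-1-yl]-3,7-dimethyloct-6-enal
Conditions: Cp2Zr(H)Cl (1.6 equiv), THF, rt, 30 min
Reagents that add atoms: none
Why: Cp2Zr(H)Cl reduces the amide to the aldehyde by hydrozirconation of the amide carbonyl and collapse of the zirconated hemiaminal on work-up, a neutral reduction that spares acetates, the alkenyl iodide and trisubstituted alkenes and does not epimerise C7.

Step 12
Reactants: 21 diacetoxy iodo aldehyde
Product: 22 (1R,2E,6E,8R,10S)-8-acetoxy-10-[(2S,3S)-3-acetoxy-6-methylhept-5-en-2-yl]-3,7-dimethylcyclodeca-2,6-dien-1-ol (dictyol numbering: 6R,7S,9R; 1(10)E,4E)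
Conditions: CrCl2 (8 equiv), NiCl2 (2 mol %), DMSO/THF 3:1, 2 mM, rt
Reagents that add atoms: none
Why: Intramolecular Nozaki–Hiyama–Kishi reaction (NiCl2-catalysed formation of the alkenylchromium species with retention of the E geometry, aldehyde-selective addition at high dilution) closes the 10-membered ring at C5–C6 and sets C6 (R) by Felkin–Anh addition anti to the C11 branch on C7, leaving the C6 hydroxyl as the only free one.

Step 13
Reactants: 22 macrocyclic dienol
Product: 24 (3S,3aR,4R,5S,7R,8aR)-5-[(2S,3S)-3-acetoxy-6-methylhept-5-en-2-yl]-3,4-dihydroxy-3-methyl-8-methylidenedecahydroazulen-7-yl acetate, via epoxy alcohol 23 (not isolated)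
Conditions: VO(acac)2 (5 mol %), t-BuOOH (1.05 equiv), CH2Cl2, 0 °C; then Me2AlCl (4 equiv), −78 → −40 °C
Reagents that add atoms: tert-butyl hydroperoxide CC(C)(C)OO
Why: Hydroxyl-directed epoxidation with VO(acac)2/t-BuOOH touches only the allylic-alcohol alkene and, from the conformer with H6 eclipsing C4=C5 (1,3-allylic strain with the C4 methyl), delivers oxygen syn to the C6 hydroxyl, after which Me2AlCl promotes the transannular epoxide–olefin cyclisation (cation–olefin type with ene-like termination) in which C1 of the C1=C10 alkene opens the epoxide at C5 with inversion (H5 syn to the C6 hydroxyl), the anti disposition of the two vinyl methyl groups in this conformer (C9 acetate pseudoaxial, C7 side chain pseudoequatorial) places H1 anti to H5 (trans ring fusion), and loss of a C14 proton to an aluminium methyl gives the exocyclic methylene.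

Step 14
Reactants: 24 hydroazulene diol
Product: 25 (3aS,4R,5S,7R,8aR)-5-[(2S,3S)-3-acetoxy-6-methylhept-5-en-2-yl]-4-hydroxy-3-methyl-8-methylidene-1,3a,4,5,6,7,8,8a-octahydroazulen-7-yl acetate (CNP0151479.2)
Conditions: Ph2S[OC(CF3)2Ph]2 (1.2 equiv), CH2Cl2, −20 → 0 °C
Reagents that add atoms: none
Why: Dehydration with the Martin sulfurane activates the tertiary C4 hydroxyl faster than the hindered secondary C6 hydroxyl and eliminates anti toward the ring methylene C3 (H5 is syn to the leaving group and cannot take part), giving the endocyclic C3=C4 alkene without touching any stereocentre.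

**Compound list**
1 | pent-4-yn-1-ol | C#CCCCO | starting material
2 | dimethyl{(1E)-5-[(dimethylalumanyl)oxy]-2-methylpent-1-en-1-yl}alumane | C[Al](C)/C=C(\C)CCCO[Al](C)C | intermediate
3 | (E)-5-iodo-4-methylpent-4-en-1-ol | OCCC/C(C)=C/I | intermediate
4 | (E)-5-iodo-4-methylpent-4-enal | O=CCC/C(C)=C/I | intermediate
5 | 3-(triphenylphosphoranylidene)butan-2-one | CC(=O)C(C)=P(c1ccccc1)(c1ccccc1)c1ccccc1 | starting material
6 | (3E,7E)-8-iodo-3,7-dimethylocta-3,7-dien-2-one | CC(=O)/C(C)=C/CC/C(C)=C/I | intermediate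
7 | 4-methylpent-3-en-1-ol | OCCC=C(C)C | starting material
8 | 4-methylpent-3-enal | O=CCC=C(C)C | intermediate
9 | (3S,4S)-3,7-dimethylocta-1,6-dien-4-yl bis[(1S,2R,3S,5S)-2,6,6-trimethylbicyclo[3.1.1]heptan-3-yl]borinate | C=C[C@H](C)[C@H](CC=C(C)C)OB([C@H]1C[C@H]2C[C@@H]([C@@H]1C)C2(C)C)[C@H]1C[C@H]2C[C@@H]([C@@H]1C)C2(C)C | intermediate
10 | (3S,4S)-3,7-dimethylocta-1,6-dien-4-ol | C=C[C@H](C)[C@H](CC=C(C)C)O | intermediate
11 | 9-{(3S,4S)-4-[(9-borabicyclo[3.3.1]nonan-9-yl)oxy]-3,7-dimethyloct-6-en-1-yl}-9-borabicyclo[3.3.1]nonane | C1CCC2CCCC1B2CC[C@H](C)[C@H](CC=C(C)C)OB1C2CCCC1CCC2 | intermediate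
12 | (3S,4S)-3,7-dimethyloct-6-ene-1,4-diol | OCC[C@H](C)[C@H](CC=C(C)C)O | intermediate
13 | (4S,5S)-4-methyl-5-(3-methylbut-2-en-1-yl)oxolan-2-ol (both anomers) | OC1C[C@H](C)[C@H](CC=C(C)C)O1 | intermediate
14 | (4S,5S)-4-methyl-5-(3-methylbut-2-en-1-yl)oxolan-2-one (cis) | O=C1C[C@H](C)[C@H](CC=C(C)C)O1 | intermediate
15 | lithium (4S,5S)-4-methyl-5-(3-methylbut-2-en-1-yl)-4,5-dihydrofuran-2-olate | [Li+].[O-]C1=C[C@H](C)[C@H](CC=C(C)C)O1 | intermediate
16 | lithium (3E,7E)-8-iodo-3,7-dimethylocta-1,3,7-trien-2-olate | [Li+].C=C([O-])/C(C)=C/CC/C(C)=C/I | intermediate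
17 | (3S,4S,5S)-3-[(3E,7E)-8-iodo-3,7-dimethyl-2-oxoocta-3,7-dien-1-yl]-4-methyl-5-(3-methylbut-2-en-1-yl)oxolan-2-one | O=C1[C@@H](CC(=O)/C(C)=C/CC/C(C)=C/I)[C@H](C)[C@H](CC=C(C)C)O1 | intermediate
18 | (3S,4S,5S)-3-[(2R,3E,7E)-2-hydroxy-8-iodo-3,7-dimethylocta-3,7-dien-1-yl]-4-methyl-5-(3-methylbut-2-en-1-yl)oxolan-2-one | O=C1[C@@H](C[C@@H](O)/C(C)=C/CC/C(C)=C/I)[C@H](C)[C@H](CC=C(C)C)O1 | intermediate
19 | (2S,3S,4S)-4-hydroxy-2-[(2R,3E,7E)-2-hydroxy-8-iodo-3,7-dimethylocta-3,7-dien-1-yl]-N-methoxy-N,3,7-trimethyloct-6-enamide | CON(C)C(=O)[C@H]([C@H](C)[C@H](CC=C(C)C)O)C[C@@H](O)/C(C)=C/CC/C(C)=C/I | intermediate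
20 | (2S,3S,4S)-4-acetoxy-2-[(2R,3E,7E)-2-acetoxy-8-iodo-3,7-dimethylocta-3,7-dien-1-yl]-N-methoxy-N,3,7-trimethyloct-6-enamide | CON(C)C(=O)[C@H]([C@H](C)[C@H](CC=C(C)C)OC(C)=O)C[C@@H](OC(C)=O)/C(C)=C/CC/C(C)=C/I | intermediate
21 | (2S,3S,4S)-4-acetoxy-2-[(2R,3E,7E)-2-acetoxy-8-iodo-3,7-dimethylocta-3,7-dien-1-yl]-3,7-dimethyloct-6-enal | O=C[C@H]([C@H](C)[C@H](CC=C(C)C)OC(C)=O)C[C@@H](OC(C)=O)/C(C)=C/CC/C(C)=C/I | intermediate
22 | (1R,2E,6E,8R,10S)-8-acetoxy-10-[(2S,3S)-3-acetoxy-6-methylhept-5-en-2-yl]-3,7-dimethylcyclodeca-2,6-dien-1-ol | C/C1=C\CC/C(C)=C/[C@H](O)[C@H]([C@H](C)[C@H](CC=C(C)C)OC(C)=O)C[C@H]1OC(C)=O | intermediate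
23 | (4S,5S)-4,5-epoxide of 22 (oxirane oxygen on the face of the C6 hydroxyl; C1=C10 still E) | C/C1=C\CC[C@]2(C)O[C@H]2[C@H](O)[C@H]([C@H](C)[C@H](CC=C(C)C)OC(C)=O)C[C@H]1OC(C)=O | intermediate
24 | (3S,3aR,4R,5S,7R,8aR)-5-[(2S,3S)-3-acetoxy-6-methylhept-5-en-2-yl]-3,4-dihydroxy-3-methyl-8-methylidenedecahydroazulen-7-yl acetate (trans-fused) | C=C1[C@H](OC(C)=O)C[C@@H]([C@H](C)[C@H](CC=C(C)C)OC(C)=O)[C@@H](O)[C@@H]2[C@@](C)(O)CC[C@@H]12 | intermediate
25 | (3aS,4R,5S,7R,8aR)-5-[(2S,3S)-3-acetoxy-6-methylhept-5-en-2-yl]-4-hydroxy-3-methyl-8-methylidene-1,3a,4,5,6,7,8,8a-octahydroazulen-7-yl acetate (CNP0151479.2) | C=C1[C@H](OC(C)=O)C[C@@H]([C@H](C)[C@H](CC=C(C)C)OC(C)=O)[C@@H](O)[C@@H]2C(C)=CC[C@@H]12 | target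

**Step count and risks**

Total steps: 14. Longest linear sequence: 11 (steps 4–14, from 7).

Steps most likely to fail:

Step 13 (epoxidation and transannular closure). The risks are a cis ring fusion, capture of the C10 cation by the neighbouring C9 acetate, loss of H1 instead of a C14 proton, and opening of the epoxide at C4 without ring closure. The fallback sets out from 22 and comes back at 25. The epoxy alcohol 23 is isolated after the same epoxidation (filtration through triethylamine-deactivated silica) and opened in wet hexafluoropropan-2-ol, so that water rather than proton loss ends the cascade and gives the C4,C10-diol F4 (C10 hydroxyl cis to the C9 acetoxy group). Both tertiary hydroxyls are then eliminated together with Ph2S[OC(CF3)2Ph]2 (2.5 equiv), which replaces step 14. This moves olefin formation out of the cationic step; it does not repair a wrong ring fusion.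

Step 12 (Ni/Cr ring closure). The risks are oligomers from the strained 10-membered closure and the wrong C6 epimer. The fallback sets out from 20 and comes back at 22. Iodine–magnesium exchange with i-PrMgCl·LiCl (THF, −40 °C, 1 mM) gives the alkenylmagnesium species, which acylates the tethered Weinreb amide on warming to 0 °C to give the macrocyclic dienone F3. Reduction with (S)-Me-CBS oxazaborolidine and BH3·SMe2 then sets C6 under reagent control and gives 22. Step 11 is no longer needed.

Step 8 (enolate heterocoupling). The risks are homodimers and low conversion with a hindered lactone enolate. The fallback sets out from 14 and comes back at 17. The lithium enolate of 14 (LiN(i-Pr)2, THF/DMPU, NaI, −78 → −20 °C) is alkylated, again anti to the C4 methyl, with 1-chloro-3-(triphenylphosphoranylidene)butan-2-one F1 (from ethyltriphenylphosphonium bromide, two equivalents of n-BuLi and chloroacetyl chloride) to give the lactone keto ylide F2. Wittig reaction of this stabilised ylide with aldehyde 4 (toluene, 90 °C) gives 17 and makes step 3 unnecessary.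

**Further compounds**
F1 | step 8 | 1-chloro-3-(triphenylphosphoranylidene)butan-2-one | ClCC(=O)C(C)=P(c1ccccc1)(c1ccccc1)c1ccccc1
F2 | step 8 | (3S,4S,5S)-4-methyl-5-(3-methylbut-2-en-1-yl)-3-[2-oxo-3-(triphenylphosphoranylidene)butyl]oxolan-2-one | O=C1[C@@H](CC(=O)C(C)=P(c2ccccc2)(c2ccccc2)c2ccccc2)[C@H](C)[C@H](CC=C(C)C)O1
F3 | step 12 | (2E,6E,8R,10S)-8-acetoxy-10-[(2S,3S)-3-acetoxy-6-methylhept-5-en-2-yl]-3,7-dimethylcyclodeca-2,6-dien-1-one | C/C1=C\CC/C(C)=C/C(=O)[C@H]([C@H](C)[C@H](CC=C(C)C)OC(C)=O)C[C@H]1OC(C)=O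
F4 | step 13 | trans-fused hydroazulene as 24 but with C10 carrying methyl and hydroxyl (hydroxyl cis to the C9 acetoxy group) in place of the methylidene | C[C@@]1(O)[C@H](OC(C)=O)C[C@@H]([C@H](C)[C@H](CC=C(C)C)OC(C)=O)[C@@H](O)[C@@H]2[C@@](C)(O)CC[C@@H]12
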